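**Plan**

- Locants (germacranolide style): ring A = C1–C5 (2-OAc; 4-OH, 4-Me = C15); cyclobutane = C1, C5, C6, C10; ring B = C6–C10 (8-OTig; 10-Me = C14); butenolide = O6–C12(=O)–C11(C13H2OAc)=C7. Exo/endo = outer/inner face of the bowl formed by rings A and B, which sit on the same cyclobutane face (cis-syn-cis).
- Retrosynthetic cuts, in order: C13–OAc and C4–OH (alkene hydration); butenolide C7=C11 and O6–C12; C8–O; the two cyclobutane edges C1–C10 and C5–C6 together; last, the two Si–O bonds of a tether, leaving two five-membered-ring pieces.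
- Enabling feature: the cyclobutane shares its C1–C5 edge with ring A and its C6–C10 edge with ring B, so the other two edges are an enone–alkene [2+2] pair, namely C1=C5 of a cyclopent-2-enone (C2=O) and the C6(O)=C10(Me) enol ether of ring B. C4 and C7 both pass through ketones later, so each can lend an endo oxygen to a diisopropylsilylene tether that forces the otherwise disfavoured syn ring fusion.
- Forward: the ring B alcohol (from cyclotene) and (S)-4-hydroxycyclopent-2-enone are joined through silicon and irradiated (rings A, B and cyclobutane complete). C2 is inverted to the acetate, the tether removed, C4/C7 oxidised, C4 methylenated, C8 oxygenated and tigloylated, the butenolide closed by intramolecular Horner–Wadsworth–Emmons reaction, C4 hydrated and C13 acetylated.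
- Stereochemistry: C4 (chiral pool) and C7 (CBS reduction) are relayed through the tether to C1, C5, C6 and C10. C2 comes from exo hydride attack then Mitsunobu inversion, C8 from exo Rubottom oxidation, C4 from exo capture of a tertiary radical.

Key step: step 4

Remark: (S)-4-hydroxycyclopent-2-en-1-one is taken as a commercial chiral-pool enone. The target SMILES is read as cis-syn-cis with O2, O4 and O8 exo and C15 endo.

**Route**

Step 1
Reactants: 1 2-hydroxy-3-methylcyclopent-2-en-1-one (cyclotene)
Product: 2 2-[(4-methoxybenzyl)oxy]-3-methylcyclopent-2-en-1-one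
Conditions: PMBCl, K2CO3, DMF, 50 °C
Reagents that add atoms: 4-methoxybenzyl chloride, COc1ccc(CCl)cc1
Why: Williamson O-alkylation of the acidic diosphenol enol fixes the future C6 oxygen as an enol ether and leaves the C7 carbonyl free.

Step 2
Reactants: 2 2-[(4-methoxybenzyl)oxy]-3-methylcyclopent-2-en-1-one
Product: 3 (R)-2-[(4-methoxybenzyl)oxy]-3-methylcyclopent-2-en-1-ol
Conditions: (S)-2-methyl-CBS-oxazaborolidine (20 mol %), catecholborane, toluene, –78 °C
Reagents that add atoms: none
Why: Corey–Bakshi–Shibata 1,2-reduction, with the substituted alkenyl arm acting as the large group, should give the (R)-carbinol; this sets C7, the anchor that later fixes the facial sense on ring B.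

Step 3
Reactants: 3 (R)-2-[(4-methoxybenzyl)oxy]-3-methylcyclopent-2-en-1-ol; 4 (S)-4-hydroxycyclopent-2-en-1-one
Product: 6 diisopropylsilanediyl bis-ether linking O7 of 3 to O4 of 4, via chlorosilane 5 (not isolated)
Conditions: iPr2SiCl2 (3 equiv), Et3N, DMAP (cat.), CH2Cl2, –40 °C; excess silane removed in vacuo; then 4, imidazole, CH2Cl2, 0 °C to rt
Reagents that add atoms: dichlorodiisopropylsilane, CC(C)[Si](Cl)(Cl)C(C)C
Why: Stepwise silylation (temporary silicon tether): the hindered allylic alcohol is silylated first with excess dichlorosilane, and the remaining Si–Cl bond is displaced by the second alcohol without touching either stereocentre.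

Step 4
Reactants: 6 diisopropylsilanediyl bis-ether
Product: 7 cis-syn-cis photoadduct: tricyclic 2-ketone with 6-(4-methoxybenzyloxy), 10-methyl and a diisopropylsilylene bridging the endo oxygens at C4 and C7 (H-1, H-5, O-6 and C-14 on one cyclobutane face, rings A and B on the other)
Conditions: hν (365 nm), degassed CH2Cl2 (5 mM), 0 °C
Reagents that add atoms: none
Why: Excitation of the cyclopentenone, intersystem crossing and addition of the triplet enone to the tethered tetrasubstituted enol ether give a 1,4-diradical that collapses to the cyclobutane, forming C5–C6 and C1–C10 in one operation. The closest known reaction type is the intramolecular enone–alkene [2+2] photocycloaddition run through a temporary silicon tether that joins two allylic alcohols as a dialkoxysilane. The cyclobutane closes in the straight (parallel, head-to-tail) mode, which also closes the seven-membered 1,3-dioxa-2-silepane (C4–O–Si–O–C7–C6–C5) cis-fused to it; both five-membered rings end cis-fused because each alkene sits in a small ring. C5 and C1 are set by C4 (the new bonds form on the face of ring A that carries the tether oxygen) and C6 and C10 by C7 in the same way; the syn relation of rings A and B should follow from the short O–Si–O bridge, which spans O4 and O7 comfortably only when C4 and C7 lie cis on the new C5–C6 bond. The step needs head-to-tail regiochemistry and syn over anti fusion: the first is secured by the tether length and by the usual preference of the donor-bearing alkene carbon (C6) for the enone β-carbon (C5), the second by anchoring the tether on the two endo oxygens.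

Step 5
Reactants: 7 photoadduct
Product: 8 2-endo alcohol of 7 (hydroxyl cis to the C4 oxygen)
Conditions: NaBH4, MeOH/THF, –20 °C
Reagents that add atoms: none
Why: Hydride reduction of the ring A ketone from the open exo face gives the endo alcohol, deliberately opposite to the target so that the next step corrects it while acylating.

Step 6
Reactants: 8 2-endo alcohol
Product: 9 2-exo acetate (silylene bridge intact)
Conditions: PPh3, DIAD, AcOH, toluene, 0 °C to rt
Reagents that add atoms: acetic acid, CC(=O)O
Why: Mitsunobu inversion: SN2 displacement of the activated endo alcohol by acetate from the open exo face installs the 2-exo acetate of the target in one operation.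

Step 7
Reactants: 9 2-exo acetate
Product: 10 4-endo,7-endo diol (2-exo-acetoxy, 6-(4-methoxybenzyloxy))
Conditions: HF·pyridine, THF/pyridine, 0 °C to rt
Reagents that add atoms: none
Why: Fluoride cleavage of the dialkoxysilane removes the tether and frees the two carbinols whose configurations are no longer needed.

Step 8
Reactants: 10 diol
Product: 11 4,7-diketone (2-exo-acetoxy, 6-(4-methoxybenzyloxy))
Conditions: Dess–Martin periodinane, pyridine, CH2Cl2, 0 °C to rt
Reagents that add atoms: none
Why: Dess–Martin oxidation of both secondary alcohols under buffered, non-basic conditions should spare the β-acetoxy ketone and the tertiary benzylic ether; C6 stays etherified, so no retro-aldol opening of the cyclobutane can occur.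

Step 9
Reactants: 11 4,7-diketone
Product: 13 4-methylene-7-ketone, via hydroxysilane 12 (not isolated)
Conditions: Me3SiCH2MgCl, CeCl3, THF, –78 °C; then aq. HF, MeCN, 0 °C
Reagents that add atoms: (trimethylsilyl)methylmagnesium chloride, C[Si](C)(C)C[Mg]Cl
Why: Peterson olefination with an organocerium reagent: the bulky, non-basic nucleophile should add only to the exposed C4 ketone (C7 is flanked by quaternary C6 and shielded on its exo face by the 4-methoxybenzyloxy group, and the β-acetoxy ketone is not enolised), and acid-induced elimination of the β-hydroxysilane gives the exocyclic methylene.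

Step 10
Reactants: 13 4-methylene-7-ketone
Product: 15 8-exo-hydroxy-7-ketone, via silyl enol ether 14 (not isolated)
Conditions: TMSOTf, Et3N, CH2Cl2, –78 to 0 °C; then dimethyldioxirane (1.0 equiv), acetone, –78 °C; then citric acid, MeOH
Reagents that add atoms: trimethylsilyl triflate, C[Si](C)(C)OS(=O)(=O)C(F)(F)F (silicon in 14 only); dimethyldioxirane, CC1(C)OO1
Why: Rubottom oxidation: the C7 ketone can enolise only towards C8, and epoxidation of the silyl enol ether (far more electron-rich than the exocyclic alkene) from the exo face of ring B sets the 8-exo hydroxyl.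

Step 11
Reactants: 15 8-exo-hydroxy-7-ketone
Product: 16 8-exo tiglate
Conditions: (E)-2-methylbut-2-enoyl chloride, pyridine, DMAP (cat.), CH2Cl2, 0 °C
Reagents that add atoms: tigloyl chloride, C/C=C(\C)C(Cl)=O
Why: DMAP-catalysed acylation of the only free hydroxyl installs the (E)-2-methylbut-2-enoate.

Step 12
Reactants: 16 8-exo tiglate
Product: 17 6-hydroxy-7-ketone (tertiary α-ketol; 2-exo-acetoxy, 4-methylene, 8-exo-tigloyloxy)
Conditions: DDQ, CH2Cl2/pH 7 buffer, 0 °C to rt
Reagents that add atoms: none
Why: Oxidative cleavage of the 4-methoxybenzyl ether frees the tertiary C6 hydroxyl; C4 is no longer a ketone by now, so the β-hydroxy ketone that would open the cyclobutane never arises.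

Step 13
Reactants: 18 diethyl (2-hydroxyethyl)phosphonate
Product: 19 diethyl {2-[(tert-butyldimethylsilyl)oxy]ethyl}phosphonate
Conditions: TBSCl, imidazole, DMF, rt
Reagents that add atoms: tert-butyldimethylsilyl chloride, CC(C)(C)[Si](C)(C)Cl
Why: Standard silylation of the primary alcohol.

Step 14
Reactants: 19 diethyl {2-[(tert-butyldimethylsilyl)oxy]ethyl}phosphonate
Product: 20 3-[(tert-butyldimethylsilyl)oxy]-2-(diethoxyphosphoryl)propanoic acid (racemic)
Conditions: LiN(iPr)2, THF, –78 °C; CO2; cold dilute HCl work-up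
Reagents that add atoms: carbon dioxide, O=C=O
Why: Carboxylation of the α-lithiated phosphonate gives the α-phosphono acid; the carbanion is kept cold to avoid loss of silyloxide.

Step 15
Reactants: 17 6-hydroxy-7-ketone; 20 3-[(tert-butyldimethylsilyl)oxy]-2-(diethoxyphosphoryl)propanoic acid
Product: 21 6-O-[3-(tert-butyldimethylsilyloxy)-2-(diethoxyphosphoryl)propanoyl] ester of 17 (mixture at the carbon α to phosphorus)
Conditions: DCC, DMAP (cat.), CH2Cl2, 0 °C to rt
Reagents that add atoms: none
Why: Steglich esterification: carbodiimide activation of an α-phosphono acid proceeds through the phosphonoketene, the usual way to acylate hindered tertiary α-ketols; the new centre α to phosphorus is lost in the next step.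

Step 16
Reactants: 21 phosphonoacyl ester
Product: 22 butenolide (C7=C11, 13-silyloxy, 4-methylene)
Conditions: LiCl, DBU, MeCN, 0 °C to rt
Reagents that add atoms: none
Why: Intramolecular Horner–Wadsworth–Emmons olefination under mild LiCl/amine conditions closes the butenolide onto the C7 ketone; the phosphonate is the most acidic site and silyloxide is too poor a leaving group to compete.

Step 17
Reactants: 22 butenolide
Product: 23 4-exo-hydroxy-4-methyl compound (13-silyloxy)
Conditions: Co(acac)2 (20 mol %), PhSiH3, O2 (1 atm), THF, rt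
Reagents that add atoms: dioxygen, O=O
Why: Mukaiyama hydration: hydrogen atom transfer from a cobalt hydride to the 1,1-disubstituted alkene, then capture of the tertiary C4 radical by O2 on the open exo face, gives the 4-exo hydroxyl with the methyl endo; the tri- and tetrasubstituted conjugated alkenes should react far more slowly.

Step 18
Reactants: 23 4-exo-hydroxy-4-methyl compound
Product: 24 13-hydroxy compound
Conditions: HF·pyridine, THF, 0 °C
Reagents that add atoms: none
Why: Fluoride cleavage of the primary silyl ether.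

Step 19
Reactants: 24 13-hydroxy compound
Product: 25 CNP0210373.1 (target)
Conditions: Ac2O, pyridine, CH2Cl2, 0 °C
Reagents that add atoms: acetic anhydride, CC(=O)OC(C)=O
Why: Acetylation of the primary alcohol; the tertiary C4 hydroxyl should not react under these conditions.

**Compound list**

1 | 2-hydroxy-3-methylcyclopent-2-en-1-one (cyclotene) | CC1=C(O)C(=O)CC1 | starting material
2 | 2-[(4-methoxybenzyl)oxy]-3-methylcyclopent-2-en-1-one | CC1=C(OCc2ccc(OC)cc2)C(=O)CC1 | intermediate
3 | (R)-2-[(4-methoxybenzyl)oxy]-3-methylcyclopent-2-en-1-ol | CC1=C(OCc2ccc(OC)cc2)[C@H](O)CC1 | intermediate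
4 | (S)-4-hydroxycyclopent-2-en-1-one | O=C1C=C[C@@H](O)C1 | starting material
5 | chlorodiisopropylsilyl ether of 3 | CC1=C(OCc2ccc(OC)cc2)[C@H](O[Si](Cl)(C(C)C)C(C)C)CC1 | intermediate
6 | diisopropylsilanediyl bis-ether of 3 (R) and 4 (S) | CC1=C(OCc2ccc(OC)cc2)[C@H](O[Si](C(C)C)(C(C)C)O[C@H]3CC(=O)C=C3)CC1 | intermediate
7 | cis-syn-cis photoadduct, 2-ketone, O4,O7-endo-silylene bridge, 6-OPMB | C1C[C@]2(C)[C@@H]3C(=O)C[C@H](O5)[C@@H]3[C@]2(OCc6ccc(OC)cc6)[C@@H]1O[Si]5(C(C)C)C(C)C | intermediate
8 | 2-endo alcohol of 7 | C1C[C@]2(C)[C@@H]3[C@H](O)C[C@H](O5)[C@@H]3[C@]2(OCc6ccc(OC)cc6)[C@@H]1O[Si]5(C(C)C)C(C)C | intermediate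
9 | 2-exo acetate, silylene bridge intact | C1C[C@]2(C)[C@@H]3[C@@H](OC(C)=O)C[C@H](O5)[C@@H]3[C@]2(OCc6ccc(OC)cc6)[C@@H]1O[Si]5(C(C)C)C(C)C | intermediate
10 | 4-endo,7-endo diol, 2-exo-OAc, 6-OPMB | C1C[C@]2(C)[C@@H]3[C@@H](OC(C)=O)C[C@H](O)[C@@H]3[C@]2(OCc5ccc(OC)cc5)[C@@H]1O | intermediate
11 | 4,7-diketone, 2-exo-OAc, 6-OPMB | C1C[C@]2(C)[C@@H]3[C@@H](OC(C)=O)CC(=O)[C@@H]3[C@]2(OCc5ccc(OC)cc5)C1=O | intermediate
12 | 4-endo-hydroxy-4-exo-(trimethylsilylmethyl)-7-ketone | C1C[C@]2(C)[C@@H]3[C@@H](OC(C)=O)C[C@](C[Si](C)(C)C)(O)[C@@H]3[C@]2(OCc5ccc(OC)cc5)C1=O | intermediate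
13 | 4-methylene-7-ketone, 2-exo-OAc, 6-OPMB | C1C[C@]2(C)[C@@H]3[C@@H](OC(C)=O)CC(=C)[C@@H]3[C@]2(OCc5ccc(OC)cc5)C1=O | intermediate
14 | C7 trimethylsilyl enol ether (C7=C8) of 13 | C=1C[C@]2(C)[C@@H]3[C@@H](OC(C)=O)CC(=C)[C@@H]3[C@]2(OCc5ccc(OC)cc5)C=1O[Si](C)(C)C | intermediate
15 | 8-exo-hydroxy-7-ketone | O[C@H]1C[C@]2(C)[C@@H]3[C@@H](OC(C)=O)CC(=C)[C@@H]3[C@]2(OCc5ccc(OC)cc5)C1=O | intermediate
16 | 8-exo tiglate, 6-OPMB | C/C=C(\C)C(=O)O[C@H]1C[C@]2(C)[C@@H]3[C@@H](OC(C)=O)CC(=C)[C@@H]3[C@]2(OCc5ccc(OC)cc5)C1=O | intermediate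
17 | 6-hydroxy-7-ketone (tertiary α-ketol), 8-exo tiglate | C/C=C(\C)C(=O)O[C@H]1C[C@]2(C)[C@@H]3[C@@H](OC(C)=O)CC(=C)[C@@H]3[C@]2(O)C1=O | intermediate
18 | diethyl (2-hydroxyethyl)phosphonate | CCOP(=O)(CCO)OCC | starting material
19 | diethyl {2-[(tert-butyldimethylsilyl)oxy]ethyl}phosphonate | CCOP(=O)(CCO[Si](C)(C)C(C)(C)C)OCC | intermediate
20 | 3-[(tert-butyldimethylsilyl)oxy]-2-(diethoxyphosphoryl)propanoic acid (racemic) | CCOP(=O)(OCC)C(CO[Si](C)(C)C(C)(C)C)C(=O)O | intermediate
21 | 6-O-phosphonoacyl ester of 17 | C/C=C(\C)C(=O)O[C@H]1C[C@]2(C)[C@@H]3[C@@H](OC(C)=O)CC(=C)[C@@H]3[C@]2(OC(=O)C(CO[Si](C)(C)C(C)(C)C)P(=O)(OCC)OCC)C1=O | intermediate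
22 | butenolide, 13-OTBS, 4-methylene | C/C=C(\C)C(=O)O[C@H]1C[C@]2(C)[C@@H]3[C@@H](OC(C)=O)CC(=C)[C@@H]3[C@@]23OC(=O)C(CO[Si](C)(C)C(C)(C)C)=C13 | intermediate
23 | 4-exo-hydroxy-4-methyl butenolide, 13-OTBS | C/C=C(\C)C(=O)O[C@H]1C[C@]2(C)[C@@H]3[C@@H](OC(C)=O)C[C@@](C)(O)[C@@H]3[C@@]23OC(=O)C(CO[Si](C)(C)C(C)(C)C)=C13 | intermediate
24 | 13-hydroxy compound | C/C=C(\C)C(=O)O[C@H]1C[C@]2(C)[C@@H]3[C@@H](OC(C)=O)C[C@@](C)(O)[C@@H]3[C@@]23OC(=O)C(CO)=C13 | intermediate
25 | CNP0210373.1: 2-exo-acetoxy-4-exo-hydroxy-4-methyl-8-exo-tigloyloxy-13-acetoxy cis-syn-cis 5-4-5 tricyclic 7(11)-en-12,6-olide | C/C=C(\C)C(=O)O[C@H]1C[C@]2(C)[C@@H]3[C@@H](OC(C)=O)C[C@@](C)(O)[C@@H]3[C@@]23OC(=O)C(COC(C)=O)=C13 | target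

**Step count and risks**

Total steps: 19. Longest linear sequence: 17 (steps 1–12 and 15–19).

Step 4 (photocycloaddition). What may go wrong: the long-bonded, flexible seven-membered silylene ring may fail to hold the two rings syn, giving anti or crossed closure; or the excited enone may decay or dimerise faster than it adds to the tetrasubstituted enol ether. Fallback, a carbon ketal tether in place of the silylene, setting out from 3 and 4 and returning at 10. Compound 4 with 2-methoxypropene and PPTS should give (S)-4-[(2-methoxypropan-2-yl)oxy]cyclopent-2-en-1-one F1. Acid-catalysed exchange of its methoxy group with 3 (PPTS, 4 Å sieves) should give the isopropylidene-linked bis-ether F2. Irradiation as in step 4 should give the 1,3-dioxepane-bridged cis-syn-cis adduct F3, in which the shorter C–O bonds and the gem-dimethyl carbon hold O4 and O7 closer together. NaBH4 should then give the 2-endo alcohol F4, Mitsunobu reaction with acetic acid the 2-exo acetate F5, and aqueous acetic acid should remove the ketal to give diol 10.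

Step 15 (acylation of the tertiary cyclobutanol). What may go wrong: the α-branched phosphono acid may not acylate the hindered C6 hydroxyl, and the α-ketol may rearrange under prolonged activation. Fallback, the smallest acyl group and a different ring closure, setting out from 17 and returning at 25. Acryloyl chloride with iPr2NEt should give the 6-O-acrylate F9. An intramolecular Morita–Baylis–Hillman reaction (PMe3) onto the C7 ketone should close the α-methylene-β-hydroxy lactone F10 (7-endo hydroxyl). Acetylation with allylic transposition (Ac2O, TMSOTf cat.) should move the double bond into conjugation and give the 13-acetoxy butenolide with the 4-methylene group F11. Mukaiyama hydration as in step 17 should then give 25 directly.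

Step 9 (methylenation of the diketone). What may go wrong: loss of chemoselectivity between the two ketones, β-elimination of the C2 acetate, or transannular aldol closure across the bowl. Fallback, differentiation of the two carbinols before oxidation, setting out from 10 and returning at 13. A sterically demanding oxoammonium oxidation (TEMPO, PhI(OAc)2) should oxidise only the less hindered C4 carbinol to the 7-endo-hydroxy-4-ketone F6. Addition of Me3SiCH2MgCl/CeCl3 should give the β-hydroxysilane F7, and aqueous HF the 4-methylene-7-endo alcohol F8. Dess–Martin oxidation of the remaining carbinol should give 13.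

Further compounds
F1 | step 4 | (S)-4-[(2-methoxypropan-2-yl)oxy]cyclopent-2-en-1-one | COC(C)(C)O[C@H]1CC(=O)C=C1
F2 | step 4 | isopropylidene-linked bis-ether of 3 and 4 | CC1=C(OCc2ccc(OC)cc2)[C@H](OC(C)(C)O[C@H]3CC(=O)C=C3)CC1
F3 | step 4 | 1,3-dioxepane-bridged cis-syn-cis photoadduct, 2-ketone | C1C[C@]2(C)[C@@H]3C(=O)C[C@H](O5)[C@@H]3[C@]2(OCc6ccc(OC)cc6)[C@@H]1OC5(C)C
F4 | step 4 | 2-endo alcohol of F3 | C1C[C@]2(C)[C@@H]3[C@H](O)C[C@H](O5)[C@@H]3[C@]2(OCc6ccc(OC)cc6)[C@@H]1OC5(C)C
F5 | step 4 | 2-exo acetate, ketal bridge intact | C1C[C@]2(C)[C@@H]3[C@@H](OC(C)=O)C[C@H](O5)[C@@H]3[C@]2(OCc6ccc(OC)cc6)[C@@H]1OC5(C)C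
F6 | step 9 | 7-endo-hydroxy-4-ketone | C1C[C@]2(C)[C@@H]3[C@@H](OC(C)=O)CC(=O)[C@@H]3[C@]2(OCc5ccc(OC)cc5)[C@@H]1O
F7 | step 9 | 4-endo-hydroxy-4-exo-(trimethylsilylmethyl)-7-endo alcohol | C1C[C@]2(C)[C@@H]3[C@@H](OC(C)=O)C[C@](C[Si](C)(C)C)(O)[C@@H]3[C@]2(OCc5ccc(OC)cc5)[C@@H]1O
F8 | step 9 | 4-methylene-7-endo alcohol | C1C[C@]2(C)[C@@H]3[C@@H](OC(C)=O)CC(=C)[C@@H]3[C@]2(OCc5ccc(OC)cc5)[C@@H]1O
F9 | step 15 | 6-O-acrylate of 17 | C/C=C(\C)C(=O)O[C@H]1C[C@]2(C)[C@@H]3[C@@H](OC(C)=O)CC(=C)[C@@H]3[C@]2(OC(=O)C=C)C1=O
F10 | step 15 | α-methylene-β-hydroxy lactone (7-endo hydroxyl) | C/C=C(\C)C(=O)O[C@H]1C[C@]2(C)[C@@H]3[C@@H](OC(C)=O)CC(=C)[C@@H]3[C@@]23OC(=O)C(=C)[C@@]13O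
F11 | step 15 | 13-acetoxy butenolide with 4-methylene | C/C=C(\C)C(=O)O[C@H]1C[C@]2(C)[C@@H]3[C@@H](OC(C)=O)CC(=C)[C@@H]3[C@@]23OC(=O)C(COC(C)=O)=C13
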